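The constants belong to no real substance; the result is computed.

The minute was my unit, and I set each step of this flask against it.

in all of them: D 4.5 mM

|  | G | L | time | remark |
|---|---|---|---|---|
| Friday's | 0.091 M | 0.137 M | 30 min | a closed flask charged with all of it at once and left for 30 min |
| Saturday's | 0.091 M | 0.137 M (fed, over 24.0 min) | 30 min | all but L at the start; L goes in evenly over 24.0 min, the run ends at 30 min |
| Sunday's | 0.091 M (fed, over 24.0 min) | 0.137 M | 30 min | all but G at the start; G goes in evenly over 24.0 min, the run ends at 30 min |
| Wednesday's | 0.091 M | 0.137 M |  | a single well-mixed tank run continuously and read at steady state, 30 min in it on average |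

    2 G → G2 (k1 = 2.11 L mol⁻¹ min⁻¹)
    G + Q → G.Q (k2 = 1.07 L mol⁻¹ min⁻¹)
    G + L + D → D + Q (k3 = 1090 L² mol⁻² min⁻¹)

- in percentages every species weighs as the G in it: one G2 or G.Q counts as two
- where a step has two of a species, its rate is k times that concentration squared, and two are used at each turn
- the stated concentrations are those of everything mixed, before any reaction; amounts are the same in each set-up
- the feed brings no volume worth counting
- run time (Friday's): 30 min

1. the set-up with the highest share of Q in all that became Q or G.Q, at the outlet or at the end ("none" if the first two lie within 2 percentage points) (Friday's / Saturday's / Sunday's / Wednesday's / none)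
2. share of Q in all that became Q or G.Q, at the outlet or at the end, Friday's
3. share of Q in all that became Q or G.Q, at the outlet or at the end, Saturday's
4. share of Q in all that became Q or G.Q, at the outlet or at the end, Sunday's
5. share of Q in all that became Q or G.Q, at the outlet or at the end, Wednesday's

G is the limiting reagent, charged at 0.091 M against 0.137 M of L. I wrote its balance. G leaves by the catalysed step, by the G + Q step and by pairing to G2. [G] stands in the first two rates, so it cancels from their ratio. Q is made per G.Q made in the ratio w[L]/[Q]. Here w is the selectivity factor, 4.58: the catalysed constant times [D], over the G + Q constant. On a repeat, [L]/[Q] is the ratio to watch.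

| Friday's, as charged | Time | The flask then |
|---|---|---|
| G by the catalysed step, half-life | 1.0 min | Q builds first |
| G by pairing, first half-life | 2.60 min | G2 forms alongside |
| Q by the G + Q step, half-life | 7.1 min | As charged, Q goes more slowly than G goes by the catalysed step |
| Run | 30 min | Longer than each rung |

For Friday's I took z, the pairing rate over the catalysed rate as charged, as 0.571. With [L] held at its charge and the G + Q step left aside, the share of G through the catalysed step is then the logarithm of one plus z, over z, or 79.1 %. I called that amount of G P, and it came to 0.0720 M. With a mean [L] of 0.101 M, the rule gave Q's share roughly as one over one plus P/(w[L]), so 86.5 %. My hand stopped there. For Wednesday's tank, Q per G.Q leaving is w[L]/[Q] minus one, since Q leaving is Q made less Q lost.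

The forecast chose Friday's, with 86.2 %, 82 %, 82.3 % and 70.4 % in the order asked. Its ground: “Friday's wins because Q is formed while L is plentiful and G is quickly used up”.

The run gave 86.3 %, 83.2 %, 82.2 % and 70.4 %, so Friday's came first. Wednesday's tank held 0.0697 M of L, with 25.7 % of the G charged in G.Q, each G.Q counted as two. The L used, less that G.Q, left 0.0556 M of Q. The rule then gave 4.75 Q leaving per G.Q, and with G.Q weighing two, Q's share came to 70.4 %.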